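**Plan**

- Numbering used: quinone ring C1(=O), C2(OH), C3(CH3), C4(=O), C5(OH), C6(C15H31). Retrosynthetic cuts, in order: the O–H groups at C2 and C5 back to OMe and OEt and the quinone back to its hydroquinone monosilyl ether; then the ring bond C1–C6; then C3–CH3 and C4–C5; then Sn–C5 and C6–chain.
- Enabling feature: C1 is a carbonyl carbon between the chain-bearing C6 and the run C2(O)–C3(CH3)–C4(O). C1–C2–C3–C4 with its three oxygens is therefore the carbon frame of a squaric ester, and C5(O)=C6 is an enol ether. Opening a cyclobutenone across C1–C4 makes C1 a ketene carbon that closes onto C6.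
- Forward order: pentadecyl chain joined to ethoxyacetylene, syn-hydrostannation, alkenyllithium added to dimethyl squarate, MeLi addition with carbonyl transposition, thermal expansion of the four-membered ring to the six-membered ring, oxidation, hydrolysis.
- Stereochemistry: the target has no stereocentre. The enol ether geometry comes from the syn-hydrostannation and is kept through tin–lithium exchange. The quaternary carbon of the cyclobutenones is racemic and disappears on ring expansion.

Key step: step 5

Remark on the chemistry: the target is a 2,5-dihydroxy-1,4-benzoquinone whose two hydroxyquinone tautomers equilibrate; the route delivers the compound as drawn. Ethoxyacetylene (solution in hexanes), 1-bromopentadecane and dimethyl squarate are taken as purchased.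

**Route**

Step 1
Reactants: 1 ethoxyacetylene (ethoxyethyne); 2 1-bromopentadecane
Product: 4 1-ethoxyheptadec-1-yne, via lithium ethoxyacetylide 3 (not isolated)
Conditions: n-BuLi, THF, −78 °C; then 2, HMPA, −78 °C → rt
Reagents that add atoms: none
Why: Deprotonation of the terminal ynol ether and SN2 alkylation of the lithium acetylide with a primary bromide in THF/HMPA (acetylide alkylation) is a standard entry to 1-alkoxyalk-1-ynes and brings in the whole pentadecyl chain at the future C6.

Step 2
Reactants: 4 1-ethoxyheptadec-1-yne
Product: 5 tributyl[(E)-1-ethoxyheptadec-1-en-1-yl]stannane (tin trans to the chain, ethoxy cis to it)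
Conditions: Bu3SnH (slow addition), Pd(PPh3)4 (cat.), THF, 0 °C → rt
Reagents that add atoms: tributyltin hydride CCCC[SnH](CCCC)CCCC
Why: Hydrostannation of a 1-alkoxyalk-1-yne under zerovalent palladium catalysis should place tin on the oxygen-bearing carbon and hydrogen on the distal carbon by syn addition, which fixes the alkene geometry.

Step 3
Reactants: 5 tributyl[(E)-1-ethoxyheptadec-1-en-1-yl]stannane; 6 dimethyl squarate (3,4-dimethoxycyclobut-3-ene-1,2-dione)
Product: 9 4-[(Z)-1-ethoxyheptadec-1-en-1-yl]-2,3-dimethoxy-4-(trimethylsilyloxy)cyclobut-2-en-1-one (racemic), via alkenyllithium 7 (not isolated), via lithium alkoxide 8 (not isolated)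
Conditions: n-BuLi, THF, −78 °C; cannulated into 6, THF, −78 °C; then Me3SiCl, −78 °C → 0 °C
Reagents that add atoms: chlorotrimethylsilane C[Si](C)(C)Cl
Why: Tin–lithium exchange keeps the alkene geometry, the α-ethoxyalkenyllithium should add 1,2 to one of the two equivalent carbonyl groups of the squaric ester (organolithium addition to a squarate), and silylation of the tertiary alkoxide in the flask frees the remaining carbonyl for the next addition; the new quaternary carbon is racemic, which is of no consequence.

Step 4
Reactants: 9 4-[(Z)-1-ethoxyheptadec-1-en-1-yl]-2,3-dimethoxy-4-(trimethylsilyloxy)cyclobut-2-en-1-one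
Product: 11 4-[(Z)-1-ethoxyheptadec-1-en-1-yl]-2-methoxy-3-methyl-4-(trimethylsilyloxy)cyclobut-2-en-1-one (racemic), via lithium alkoxide 10 (not isolated)
Conditions: MeLi, THF, −78 °C; then (CF3CO)2O, −78 °C; cold aq. NaHCO3
Reagents that add atoms: methyllithium [Li]C; water O
Why: 1,2-Addition of MeLi to the remaining carbonyl, O-trifluoroacetylation of alkoxide 10, ionisation to a methoxy-stabilised allyl cation and hydrolysis of its oxocarbenium end (the acid-triggered 1,3-carbonyl transposition used to turn squarate 1,2-adducts into substituted cyclobutenones) should move the carbonyl to the other neighbour of the quaternary carbon and leave methyl on the ring alkene, the pattern that puts methyl para to pentadecyl after ring expansion.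

Step 5
Reactants: 11 4-[(Z)-1-ethoxyheptadec-1-en-1-yl]-2-methoxy-3-methyl-4-(trimethylsilyloxy)cyclobut-2-en-1-one
Product: 14 3-ethoxy-6-methoxy-5-methyl-2-pentadecyl-4-(trimethylsilyloxy)phenol, via dienylketene 12 (not isolated), via cyclohexadienone 13 (not isolated)
Conditions: p-xylene (degassed), 138 °C, Ar
Reagents that add atoms: none
Why: Heating should open the cyclobutenone by conrotatory 4π-electrocyclic cleavage of the C(=O)–C(OSiMe3) bond to dienylketene 12, whose electrophilic ketene carbon (future quinone C1) and electron-rich enol-ether terminus CH–C15H31 (future C6) then join in a disrotatory 6π-electrocyclisation to cyclohexa-2,4-dienone 13, and enolisation of its C6–H gives the aromatic phenol 14. The closest known reaction type is the Moore rearrangement of 4-alkenyl- and 4-aryl-4-oxycyclobutenones to hydroquinones. The one ring formed, the six-membered carbocycle, is closed by 6π-electrocyclisation of a 1,3,5-triene in which the ketene C=C is one of the three double bonds. No stereocentre survives, because the sp3 carbon C6 of 13 becomes planar on aromatisation. The step needs the alkenyl group and not the silyloxy group to turn inward during ring opening, which is secured by the strong preference of an oxygen donor on the sp3 carbon of a cyclobutenone for outward rotation; closure is helped further by the (Z)-enol ether geometry, which places hydrogen and not the chain on the inside of the triene terminus. The positions of all six ring substituents follow from the connectivity of 11, so no regiochemical choice arises.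

Step 6
Reactants: 14 3-ethoxy-6-methoxy-5-methyl-2-pentadecyl-4-(trimethylsilyloxy)phenol
Product: 15 2-ethoxy-5-methoxy-6-methyl-3-pentadecylcyclohexa-2,5-diene-1,4-dione
Conditions: (NH4)2Ce(NO3)6, MeCN/H2O, 0 °C
Reagents that add atoms: none
Why: Two-electron oxidation of a para-silyloxyphenol by tetravalent cerium with loss of the silyl group (oxidative desilylation of a hydroquinone monosilyl ether to the quinone) should be fast at 0 °C and leave the two alkoxy groups in place.

Step 7
Reactants: 15 2-ethoxy-5-methoxy-6-methyl-3-pentadecylcyclohexa-2,5-diene-1,4-dione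
Product: 17 2,5-dihydroxy-3-methyl-6-pentadecylcyclohexa-2,5-diene-1,4-dione (CNP0605960.0), via disodium salt 16 (not isolated)
Conditions: 2 M NaOH aq., EtOH, N2, 50 °C; then 2 M HCl, 0 °C
Reagents that add atoms: sodium hydroxide [Na+].[OH-]
Why: Both alkoxy groups are vinylogous esters of the quinone carbonyls and should be exchanged for hydroxide by addition–elimination (saponification of alkoxyquinones), the stable dianion 16 shielding the ring from further attack until acidification releases the dihydroxyquinone.

**Compound list**

1 | ethoxyacetylene (ethoxyethyne) | C#COCC | starting material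
2 | 1-bromopentadecane | CCCCCCCCCCCCCCCBr | starting material
3 | lithium ethoxyacetylide | [Li]C#COCC | intermediate
4 | 1-ethoxyheptadec-1-yne | CCCCCCCCCCCCCCCC#COCC | intermediate
5 | tributyl[(E)-1-ethoxyheptadec-1-en-1-yl]stannane | CCCCCCCCCCCCCCC/C=C(\OCC)/[Sn](CCCC)(CCCC)CCCC | intermediate
6 | dimethyl squarate (3,4-dimethoxycyclobut-3-ene-1,2-dione) | COC1=C(OC)C(=O)C1=O | starting material
7 | [(Z)-1-ethoxyheptadec-1-en-1-yl]lithium | CCCCCCCCCCCCCCC/C=C(\OCC)/[Li] | intermediate
8 | lithium 1-[(Z)-1-ethoxyheptadec-1-en-1-yl]-2,3-dimethoxy-4-oxocyclobut-2-en-1-olate (racemic) | CCCCCCCCCCCCCCC/C=C(\OCC)/C1(O[Li])C(OC)=C(OC)C1=O | intermediate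
9 | 4-[(Z)-1-ethoxyheptadec-1-en-1-yl]-2,3-dimethoxy-4-(trimethylsilyloxy)cyclobut-2-en-1-one (racemic) | CCCCCCCCCCCCCCC/C=C(\OCC)/C1(O[Si](C)(C)C)C(OC)=C(OC)C1=O | intermediate
10 | lithium 4-[(Z)-1-ethoxyheptadec-1-en-1-yl]-2,3-dimethoxy-1-methyl-4-(trimethylsilyloxy)cyclobut-2-en-1-olate (mixture of diastereomers, each racemic) | CCCCCCCCCCCCCCC/C=C(\OCC)/C1(O[Si](C)(C)C)C(OC)=C(OC)C1(C)O[Li] | intermediate
11 | 4-[(Z)-1-ethoxyheptadec-1-en-1-yl]-2-methoxy-3-methyl-4-(trimethylsilyloxy)cyclobut-2-en-1-one (racemic) | CCCCCCCCCCCCCCC/C=C(\OCC)/C1(O[Si](C)(C)C)C(C)=C(OC)C1=O | intermediate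
12 | (3E,5Z)-5-ethoxy-2-methoxy-3-methyl-4-(trimethylsilyloxy)henicosa-1,3,5-trien-1-one | O=C=C(OC)/C(C)=C(/O[Si](C)(C)C)\C(OCC)=C\CCCCCCCCCCCCCCC | intermediate
13 | 5-ethoxy-2-methoxy-3-methyl-6-pentadecyl-4-(trimethylsilyloxy)cyclohexa-2,4-dien-1-one (racemic) | CCCCCCCCCCCCCCCC1C(=O)C(OC)=C(C)C(O[Si](C)(C)C)=C1OCC | intermediate
14 | 3-ethoxy-6-methoxy-5-methyl-2-pentadecyl-4-(trimethylsilyloxy)phenol | CCCCCCCCCCCCCCCc1c(O)c(OC)c(C)c(O[Si](C)(C)C)c1OCC | intermediate
15 | 2-ethoxy-5-methoxy-6-methyl-3-pentadecylcyclohexa-2,5-diene-1,4-dione | CCCCCCCCCCCCCCCC1=C(OCC)C(=O)C(C)=C(OC)C1=O | intermediate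
16 | disodium 2-methyl-3,6-dioxo-5-pentadecylcyclohexa-1,4-diene-1,4-diolate | CCCCCCCCCCCCCCCC1=C([O-])C(=O)C(C)=C([O-])C1=O.[Na+].[Na+] | intermediate
17 | 2,5-dihydroxy-3-methyl-6-pentadecylcyclohexa-2,5-diene-1,4-dione | CCCCCCCCCCCCCCCC1=C(O)C(=O)C(C)=C(O)C1=O | target

**Count**

Total steps: 7. Longest linear sequence: 7 steps (1 and 2 through 4, 5, 9, 11, 14, 15 to 17).

**Steps most likely to fail**

1. Step 4. What may go wrong: the electron-rich enol ether may not survive the electrophilic, acidic transposition (protonation or C-trifluoroacetylation of the double bond, hydrolysis to the ketone on work-up), or the silyl ether may be lost so that ionisation is no longer confined to the new carbinol. The fallback sets out from 2 and 6 and comes back to the route at 17; it keeps the ring closure between C1 and C6 but carries no enol ether through the transposition and adds the oxygen at C5 after the ring is made.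
   - Compound 2 is treated with LiC≡CH·H2NCH2CH2NH2 in DMSO to give heptadec-1-yne F1.
   - Its lithium acetylide (n-BuLi, THF, −78 °C) is added to 6 and the alkoxide is silylated with Me3SiCl to give 4-(heptadec-1-yn-1-yl)-2,3-dimethoxy-4-(trimethylsilyloxy)cyclobut-2-en-1-one F2.
   - MeLi and then (CF3CO)2O at −78 °C give 4-(heptadec-1-yn-1-yl)-2-methoxy-3-methyl-4-(trimethylsilyloxy)cyclobut-2-en-1-one F3.
   - 1 M HCl in THF at 0 °C frees the carbinol, 4-(heptadec-1-yn-1-yl)-4-hydroxy-2-methoxy-3-methylcyclobut-2-en-1-one F4.
   - Thermolysis in p-xylene at 138 °C (ring opening, closure of the ketene carbon onto the distal alkyne carbon, hydrogen transfer from the hydroxyl group) should give 3-methoxy-2-methyl-5-pentadecylcyclohexa-2,5-diene-1,4-dione F5.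
   - Thiele–Winter acetoxylation (Ac2O, BF3·OEt2) at the one free ring position gives 5-methoxy-6-methyl-3-pentadecylbenzene-1,2,4-triyl triacetate F6.
   - Saponification in air (2 M NaOH aq., EtOH; then HCl) cleaves the acetates and the methoxy group and oxidises the ring to 17.

2. Step 5. What may go wrong: the dienylketene may be consumed before it closes (dimerisation, capture by traces of water or by the phenol already formed), or ring opening with the wrong sense of rotation may leave the alkenyl group outside, out of reach of the ketene. The fallback sets out from 2 and comes back to the route at 17; it gives up ring construction and takes the six-membered ring from an arene.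
   - Purchased 1,2,4,5-tetramethoxybenzene is lithiated (n-BuLi, THF, 0 °C) and methylated with MeI to 1,2,4,5-tetramethoxy-3-methylbenzene F7.
   - A second lithiation at the last ring hydrogen (n-BuLi, TMEDA, THF, 0 °C) and alkylation with 2 give 1,2,4,5-tetramethoxy-3-methyl-6-pentadecylbenzene F8.
   - Oxidative demethylation with (NH4)2Ce(NO3)6 in MeCN/H2O gives 2,5-dimethoxy-3-methyl-6-pentadecylcyclohexa-2,5-diene-1,4-dione F9. Oxidation at the other para pair of methoxy groups would give an isomer that hydrolyses to the same product.
   - Hydrolysis under the conditions of step 7 gives 17.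

3. Step 2. What may go wrong: hydrostannation with the opposite regiochemistry (tin on the distal carbon), or protodestannylation of the acid-labile α-stannyl enol ether during purification. The fallback sets out from 4 and comes back to the route at 7, without tin.
   - Compound 4 is semihydrogenated (H2, Pd/CaCO3 poisoned with Pb(OAc)2, quinoline, hexane) to (Z)-1-ethoxyheptadec-1-ene F10.
   - α-Lithiation with t-BuLi in THF (−78 °C → 0 °C), the conditions that lithiate the cyclic (Z)-enol ether 3,4-dihydro-2H-pyran next to oxygen, should give 7 with lithium trans to the chain. Compound 7 is then added to 6 and silylated as in step 3.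

**Further compounds**

F1 | step 4 | heptadec-1-yne | CCCCCCCCCCCCCCCC#C
F2 | step 4 | 4-(heptadec-1-yn-1-yl)-2,3-dimethoxy-4-(trimethylsilyloxy)cyclobut-2-en-1-one (racemic) | CCCCCCCCCCCCCCCC#CC1(O[Si](C)(C)C)C(OC)=C(OC)C1=O
F3 | step 4 | 4-(heptadec-1-yn-1-yl)-2-methoxy-3-methyl-4-(trimethylsilyloxy)cyclobut-2-en-1-one (racemic) | CCCCCCCCCCCCCCCC#CC1(O[Si](C)(C)C)C(C)=C(OC)C1=O
F4 | step 4 | 4-(heptadec-1-yn-1-yl)-4-hydroxy-2-methoxy-3-methylcyclobut-2-en-1-one (racemic) | CCCCCCCCCCCCCCCC#CC1(O)C(C)=C(OC)C1=O
F5 | step 4 | 3-methoxy-2-methyl-5-pentadecylcyclohexa-2,5-diene-1,4-dione | CCCCCCCCCCCCCCCC1=CC(=O)C(C)=C(OC)C1=O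
F6 | step 4 | 5-methoxy-6-methyl-3-pentadecylbenzene-1,2,4-triyl triacetate | CCCCCCCCCCCCCCCc1c(OC(C)=O)c(OC)c(C)c(OC(C)=O)c1OC(C)=O
F7 | step 5 | 1,2,4,5-tetramethoxy-3-methylbenzene | COc1cc(OC)c(OC)c(C)c1OC
F8 | step 5 | 1,2,4,5-tetramethoxy-3-methyl-6-pentadecylbenzene | CCCCCCCCCCCCCCCc1c(OC)c(OC)c(C)c(OC)c1OC
F9 | step 5 | 2,5-dimethoxy-3-methyl-6-pentadecylcyclohexa-2,5-diene-1,4-dione | CCCCCCCCCCCCCCCC1=C(OC)C(=O)C(C)=C(OC)C1=O
F10 | step 2 | (Z)-1-ethoxyheptadec-1-ene | CCCCCCCCCCCCCCC/C=C\OCC
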